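**Retrosynthetic overview**

1. Feature: the 2,3-dihydrobenzofuran ring O1–C2–C3–C3a–C7a with an aryl group on C2 and a one-carbon group on C3 is a contracted chroman-4-one. Bond C3–C3a is made by moving the benzo-ring carbon C4a of a flavanone from the carbonyl carbon C4 to C3, and old C4 leaves the ring to become the CH2OH carbon. (Ring A = benzo ring, ring B = 2-aryl ring.)
2. Target 15 ⇐ cinnamate 14 (hydrogenation) ⇐ aryl bromide 12 + methyl acrylate (Heck) ⇐ ester 11 (reduction of the C3 ester, loss of the pivalate).
3. Ester 11 ⇐ (2S)-flavanone 8 by oxidative 1,2-shift of ring A with trivalent iodine. C2 is carried over and C3 is set trans to it.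
4. Flavanone 8 ⇐ chromone 4 + arylboronic acid 7 (C2–aryl bond and C2 stereocentre by enantioselective 1,4-addition); 4 ⇐ acetophenone 1 (bromination, amide acetal); 7 ⇐ phenol boronate 5.
5. Ring order: both benzene rings are bought; the pyranone ring is closed in step 2 and contracted to the dihydrofuran in step 6.

Key step: step 6

Assumption: the pyridine-oxazoline ligand is taken to shield the same enone face of chromone 4 as it does for 3-substituted cyclohexenones. This points to the (R)-ligand for the (2S)-flavanone; the assignment should be confirmed on the first batch and the antipodal ligand used if it proves opposite.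

**Route**

Step 1
Reactants: 1 2'-hydroxy-3'-methoxyacetophenone
Product: 2 5'-bromo-2'-hydroxy-3'-methoxyacetophenone
Conditions: NBS (1.05 equiv), MeCN, 0 °C to rt
Reagents that add atoms: N-bromosuccinimide, O=C1CCC(=O)N1Br
Why: Electrophilic aromatic bromination: the free phenol is the strongest donor and its para position (C5') is open, whereas C4' and C6' are activated only by the methoxy group, so NBS in MeCN should brominate C5' and, without radical initiation or strong acid, leave the acetyl CH3 alone.

Step 2
Reactants: 2 5'-bromo-2'-hydroxy-3'-methoxyacetophenone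
Product: 4 6-bromo-8-methoxy-4H-chromen-4-one, via (E)-dimethylamino enone 3 (not isolated)
Conditions: Me2NCH(OMe)2, toluene, 100 °C; evaporate; then conc. HCl, CH2Cl2, 40 °C
Reagents that add atoms: N,N-dimethylformamide dimethyl acetal, COC(OC)N(C)C
Why: Enaminone chromone synthesis: the acetyl CH3 condenses with the amide acetal to the vinylogous amide 3, and acid then drives conjugate addition of the phenol oxygen to the β-carbon and loss of dimethylamine, which closes the pyranone ring of 4 with C2 and C3 unsubstituted.

Step 3
Reactants: 5 2,6-dimethoxy-4-(4,4,5,5-tetramethyl-1,3,2-dioxaborolan-2-yl)phenol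
Product: 6 2,6-dimethoxy-4-(4,4,5,5-tetramethyl-1,3,2-dioxaborolan-2-yl)phenyl pivalate
Conditions: t-BuCOCl, Et3N, DMAP (cat.), CH2Cl2, 0 °C to rt
Reagents that add atoms: pivaloyl chloride, CC(C)(C)C(=O)Cl
Why: DMAP-catalysed O-acylation of the hindered phenol; the pivalate should survive periodate, divalent palladium catalysis and H2SO4/orthoformate, and an acyloxy group donates far less to ring B than a free or alkylated phenol, which matters in step 6.

Step 4
Reactants: 6 2,6-dimethoxy-4-(4,4,5,5-tetramethyl-1,3,2-dioxaborolan-2-yl)phenyl pivalate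
Product: 7 [3,5-dimethoxy-4-(pivaloyloxy)phenyl]boronic acid
Conditions: NaIO4, NH4OAc, acetone/H2O (1:1), rt
Reagents that add atoms: water, O
Why: Oxidative cleavage of the pinacol by periodate pulls the boronate hydrolysis equilibrium to the free boronic acid, the form that transmetalates to cationic divalent palladium without base; the phenol is already acylated, so periodate finds no electron-rich phenol to oxidise.

Step 5
Reactants: 4 6-bromo-8-methoxy-4H-chromen-4-one; 7 [3,5-dimethoxy-4-(pivaloyloxy)phenyl]boronic acid (2 equiv)
Product: 8 (2S)-6-bromo-8-methoxy-2-[3,5-dimethoxy-4-(pivaloyloxy)phenyl]chroman-4-one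
Conditions: Pd(OCOCF3)2 (5 mol %), (R)-t-BuPyOx (6 mol %), NH4PF6 (30 mol %), H2O (5 equiv), ClCH2CH2Cl, 60 °C; recrystallisation if the enantiomeric purity needs raising
Reagents that add atoms: none
Why: Palladium-catalysed asymmetric conjugate addition of an arylboronic acid to a chromone: transmetalation gives a cationic aryl–palladium pyridine-oxazoline complex, the aryl group is delivered to C2 by enantiodetermining migratory insertion of C2=C3 with the tert-butyl group of the oxazoline shielding one enone face (the (R)-ligand is expected to give 2S), and water protonates the palladium enolate; the base-free medium gives the flavanone no chance to racemise by retro-oxa-Michael opening, and phosphine-free divalent palladium should leave the aryl bromide alone.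

Step 6
Reactants: 8 (2S)-6-bromo-8-methoxy-2-[3,5-dimethoxy-4-(pivaloyloxy)phenyl]chroman-4-one
Product: 11 methyl (2S,3S)-5-bromo-7-methoxy-2-[3,5-dimethoxy-4-(pivaloyloxy)phenyl]-2,3-dihydrobenzofuran-3-carboxylate, via 4-methoxy-2H-chromene enol ether 9 (not isolated), via trans-3-iodanyl dimethyl ketal 10 (not isolated)
Conditions: PhI(OAc)2 (1.3 equiv), conc. H2SO4, HC(OMe)3, rt; then aq. NaHCO3
Reagents that add atoms: trimethyl orthoformate, COC(OC)OC
Why: Acid and the orthoformate turn the ketone of 8 into its dimethyl ketal and the enol ether 9, the trivalent iodine electrophile adds to C3 of 9 on the face away from the C2 aryl group with capture of methanol at C4 to give the 2,3-trans iodane 10, and the ring A carbon C4a then shifts from C4 to C3 as PhI leaves, the dimethoxycarbenium ion (an orthoester after methanol capture) collapsing to the methyl ester on work-up. This is the oxidative 1,2-aryl-shift ring contraction known for flavanones with PhI(OAc)2 or Tl(NO3)3 in trimethyl orthoformate, a relative of the semipinacol and quasi-Favorskii contractions. The ring O1–C2–C3–C3a–C7a is closed by contraction, not by cyclisation of a chain: C4a displaces iodobenzene at C3 through a bridged phenonium-type (formally 3-exo-tet) transition state, which makes the C3–C3a bond and pushes old C4 out as the exocyclic ester carbon. C2 takes no part and keeps the S configuration of step 5, and the new C3 centre is set by C2, because iodine enters anti to the aryl group and is displaced with inversion, which places the ester trans to the aryl group (2S,3S), also the more stable epimer to which any cis ester should drift by acid enolisation. The step needs the shift of ring A in preference to the shift of ring B (isoflavone), to elimination (flavone), to acid opening to the chalcone and to attack of iodine on the dimethoxyaryl ring: in the diequatorial 2-aryl/3-iodanyl half-chair the C3–iodine bond is antiperiplanar to the C4–C4a ring bond and not to the C2–aryl bond, C4a is ortho to the donor O1, and the acyloxy group para to C2 in ring B withholds the donation that would favour cleavage or migration at C2. The aryl bromide, the pivalate and the methyl ethers should be inert at room temperature.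

Step 7
Reactants: 11 methyl (2S,3S)-5-bromo-7-methoxy-2-[3,5-dimethoxy-4-(pivaloyloxy)phenyl]-2,3-dihydrobenzofuran-3-carboxylate
Product: 12 4-[(2S,3R)-5-bromo-3-(hydroxymethyl)-7-methoxy-2,3-dihydrobenzofuran-2-yl]-2,6-dimethoxyphenol
Conditions: i-Bu2AlH (5 equiv), CH2Cl2, −78 to 0 °C; aq. KNaC4H4O6 (potassium sodium tartrate)
Reagents that add atoms: none
Why: Ester reduction with an aluminium hydride: i-Bu2AlH takes the C3 methyl ester through the aldehyde to the primary alcohol and also cleaves the aryl pivalate reductively, so the phenol is unmasked in the same flask; the aryl bromide and the benzylic C2–O1 ether are inert at or below 0 °C, C2 is untouched and C3 keeps the trans arrangement, which is the stable one even if the aldehyde stage enolises (the descriptor changes to 3R only through priorities).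

Step 8
Reactants: 12 4-[(2S,3R)-5-bromo-3-(hydroxymethyl)-7-methoxy-2,3-dihydrobenzofuran-2-yl]-2,6-dimethoxyphenol; 13 methyl acrylate
Product: 14 methyl (E)-3-[(2S,3R)-2-(4-hydroxy-3,5-dimethoxyphenyl)-3-(hydroxymethyl)-7-methoxy-2,3-dihydrobenzofuran-5-yl]prop-2-enoate
Conditions: Pd(OAc)2 (5 mol %), P(o-tol)3 (12 mol %), Et3N, DMF, 90 °C, under N2
Reagents that add atoms: none
Why: Mizoroki–Heck reaction: zerovalent palladium inserts into the C5–Br bond, syn carbopalladation of the acrylate at its terminal carbon and syn β-hydride elimination give the E-cinnamate, and free phenolic and primary hydroxyl groups are tolerated with an amine base; no stereocentre takes part.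

Step 9
Reactants: 14 methyl (E)-3-[(2S,3R)-2-(4-hydroxy-3,5-dimethoxyphenyl)-3-(hydroxymethyl)-7-methoxy-2,3-dihydrobenzofuran-5-yl]prop-2-enoate
Product: 15 methyl 3-[(2S,3R)-2-(4-hydroxy-3,5-dimethoxyphenyl)-3-(hydroxymethyl)-7-methoxy-2,3-dihydrobenzofuran-5-yl]propanoate
Conditions: H2 (1 atm), 10% Pd/C, EtOAc, rt
Reagents that add atoms: none
Why: Heterogeneous catalytic hydrogenation saturates the conjugated C=C bond; at 1 atm in EtOAc at room temperature the benzylic C2–O1 bond of the dihydrobenzofuran should not be hydrogenolysed at a competitive rate, and neither stereocentre is affected.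

**Compound list**

1 | 2'-hydroxy-3'-methoxyacetophenone | CC(=O)c1cccc(OC)c1O | starting material
2 | 5'-bromo-2'-hydroxy-3'-methoxyacetophenone | CC(=O)c1cc(Br)cc(OC)c1O | intermediate
3 | (E)-1-(5-bromo-2-hydroxy-3-methoxyphenyl)-3-(dimethylamino)prop-2-en-1-one | CN(C)/C=C/C(=O)c1cc(Br)cc(OC)c1O | intermediate (not isolated)
4 | 6-bromo-8-methoxy-4H-chromen-4-one | O=c1ccoc2c(OC)cc(Br)cc12 | intermediate
5 | 2,6-dimethoxy-4-(4,4,5,5-tetramethyl-1,3,2-dioxaborolan-2-yl)phenol | COc1cc(B2OC(C)(C)C(C)(C)O2)cc(OC)c1O | starting material
6 | 2,6-dimethoxy-4-(4,4,5,5-tetramethyl-1,3,2-dioxaborolan-2-yl)phenyl pivalate | COc1cc(B2OC(C)(C)C(C)(C)O2)cc(OC)c1OC(=O)C(C)(C)C | intermediate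
7 | [3,5-dimethoxy-4-(pivaloyloxy)phenyl]boronic acid | COc1cc(B(O)O)cc(OC)c1OC(=O)C(C)(C)C | intermediate
8 | (2S)-6-bromo-8-methoxy-2-[3,5-dimethoxy-4-(pivaloyloxy)phenyl]chroman-4-one | O=C1C[C@@H](c2cc(OC)c(OC(=O)C(C)(C)C)c(OC)c2)Oc2c(OC)cc(Br)cc12 | intermediate
9 | (2S)-6-bromo-4,8-dimethoxy-2-[3,5-dimethoxy-4-(pivaloyloxy)phenyl]-2H-chromene | COC1=C[C@@H](c2cc(OC)c(OC(=O)C(C)(C)C)c(OC)c2)Oc2c(OC)cc(Br)cc12 | intermediate (not isolated)
10 | (2R,3R)-3-[acetoxy(phenyl)-λ3-iodanyl]-6-bromo-4,4,8-trimethoxy-2-[3,5-dimethoxy-4-(pivaloyloxy)phenyl]chromane (2,3-trans; C2 arranged as in 8) | COC1(OC)[C@H](I(OC(C)=O)c2ccccc2)[C@@H](c2cc(OC)c(OC(=O)C(C)(C)C)c(OC)c2)Oc2c(OC)cc(Br)cc12 | intermediate (not isolated)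
11 | methyl (2S,3S)-5-bromo-7-methoxy-2-[3,5-dimethoxy-4-(pivaloyloxy)phenyl]-2,3-dihydrobenzofuran-3-carboxylate (2,3-trans) | Brc1cc(OC)c2c(c1)[C@H](C(=O)OC)[C@@H](c1cc(OC)c(OC(=O)C(C)(C)C)c(OC)c1)O2 | intermediate
12 | 4-[(2S,3R)-5-bromo-3-(hydroxymethyl)-7-methoxy-2,3-dihydrobenzofuran-2-yl]-2,6-dimethoxyphenol | Brc1cc(OC)c2c(c1)[C@H](CO)[C@@H](c1cc(OC)c(O)c(OC)c1)O2 | intermediate
13 | methyl acrylate | C=CC(=O)OC | starting material
14 | methyl (E)-3-[(2S,3R)-2-(4-hydroxy-3,5-dimethoxyphenyl)-3-(hydroxymethyl)-7-methoxy-2,3-dihydrobenzofuran-5-yl]prop-2-enoate | COC(=O)/C=C/c1cc(OC)c2c(c1)[C@H](CO)[C@@H](c1cc(OC)c(O)c(OC)c1)O2 | intermediate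
15 | methyl 3-[(2S,3R)-2-(4-hydroxy-3,5-dimethoxyphenyl)-3-(hydroxymethyl)-7-methoxy-2,3-dihydrobenzofuran-5-yl]propanoate | COC(=O)CCc1cc(OC)c2c(c1)[C@H](CO)[C@@H](c1cc(OC)c(O)c(OC)c1)O2 | target

**Step count**

Total: 9 steps. Longest linear sequence: 7 steps (1 → 2 → 4 → 8 → 11 → 12 → 14 → 15, that is steps 1, 2, 5, 6, 7, 8 and 9); steps 3 and 4 form the short side arm to 7.

**Steps most likely to fail**

1. Step 6 (ring contraction). The iodane may be consumed along the wrong channel: shift of ring B instead of ring A, elimination to the flavone, plain α-methoxylation if the meta bromine and methoxy groups slow the shift of C4a, attack of trivalent iodine on the dimethoxyaryl ring, or acid opening of the pyranone with erosion of C2.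
Fallback, from 8 back to 11, by a carbene (Wolff) shift of the same ring A carbon. Compound 8 would be deprotonated with LiN(SiMe3)2 in THF at −78 °C and acylated with CF3CO2CH2CF3 to the 3-trifluoroacetyl flavanone F1. Detrifluoroacetylative diazo transfer with MeSO2N3, Et3N and one equivalent of water in MeCN should give the 3-diazo flavanone F2. Irradiation of F2 at 365 nm in MeOH should expel N2 and move C4a from C4 to the carbene carbon C3, and the ketene is captured by methanol as the methyl ester. Brief exposure to catalytic NaOMe in MeOH at 0 °C should bring any cis ester to the trans ester 11. The cold, short enolate stage is meant to keep the C2 centre from opening.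

2. Step 5 (asymmetric conjugate addition). Transmetalation of the hindered, acyloxy-substituted boronic acid may be slow, so that protodeboronation and precipitation of palladium black outrun the addition; the facial selectivity on the 8-methoxychromone may be poor or of the opposite sense.
Fallback, from 4 and 7 back to 8, by kinetic resolution instead of enantioselective C–C bond formation. The addition would be run with the achiral ligand 2,2'-bipyridine and Pd(OCOCF3)2 to give the racemic flavanone F3. Transfer hydrogenation with RuCl(p-cymene)[(R,R)-TsDPEN] and HCO2H/Et3N, stopped near half conversion, is expected to reduce the (2R)-enantiomer faster to the cis-(2R,4R)-flavan-4-ol F4 and to leave the (2S)-ketone. The unreacted (2S)-flavanone is separated by chromatography and is 8.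

3. Step 8 (Heck reaction). Oxidative addition into the electron-rich aryl bromide may be sluggish and the catalyst may decay; at 90 °C with base the free p-hydroxybenzyl aryl ether may open through a quinone methide and blur the C2 configuration; the acrylate may oligomerise.
Fallback, from 12 directly to 15, by sp2–sp3 coupling of the saturated chain on a protected substrate. Both hydroxyl groups of 12 would be silylated with t-BuMe2SiCl and imidazole in DMF to the bis(tert-butyldimethylsilyl) ether F5. The zinc homoenolate (3-methoxy-3-oxopropyl)zinc bromide F6 would be made from methyl 3-bromopropanoate and zinc dust with LiCl in THF. Negishi coupling of F5 with F6 under Pd(OAc)2/SPhos in THF at 25–40 °C should give the bis-silyl ether of the target F7. Bu4NF buffered with AcOH in THF then removes both silyl groups to give 15, so steps 8 and 9 are bypassed.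

**Further compounds**

F1 | step 6 | (2S)-6-bromo-8-methoxy-2-[3,5-dimethoxy-4-(pivaloyloxy)phenyl]-3-(trifluoroacetyl)chroman-4-one (C3 unassigned, enolisable) | O=C1c2cc(Br)cc(OC)c2O[C@H](c2cc(OC)c(OC(=O)C(C)(C)C)c(OC)c2)C1C(=O)C(F)(F)F
F2 | step 6 | (2R)-6-bromo-3-diazo-8-methoxy-2-[3,5-dimethoxy-4-(pivaloyloxy)phenyl]chroman-4-one (C2 arranged as in 8; descriptor changed by priorities) | O=C1c2cc(Br)cc(OC)c2O[C@H](c2cc(OC)c(OC(=O)C(C)(C)C)c(OC)c2)C1=[N+]=[N-]
F3 | step 5 | racemic 6-bromo-8-methoxy-2-[3,5-dimethoxy-4-(pivaloyloxy)phenyl]chroman-4-one | O=C1CC(c2cc(OC)c(OC(=O)C(C)(C)C)c(OC)c2)Oc2c(OC)cc(Br)cc12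
F4 | step 5 | (2R,4R)-6-bromo-8-methoxy-2-[3,5-dimethoxy-4-(pivaloyloxy)phenyl]chroman-4-ol (2,4-cis) | O[C@@H]1C[C@H](c2cc(OC)c(OC(=O)C(C)(C)C)c(OC)c2)Oc2c(OC)cc(Br)cc12
F5 | step 8 | (2S,3R)-5-bromo-3-[(tert-butyldimethylsilyloxy)methyl]-2-[4-(tert-butyldimethylsilyloxy)-3,5-dimethoxyphenyl]-7-methoxy-2,3-dihydrobenzofuran | Brc1cc(OC)c2c(c1)[C@H](CO[Si](C)(C)C(C)(C)C)[C@@H](c1cc(OC)c(O[Si](C)(C)C(C)(C)C)c(OC)c1)O2
F6 | step 8 | (3-methoxy-3-oxopropyl)zinc bromide | COC(=O)CC[Zn]Br
F7 | step 8 | methyl 3-[(2S,3R)-3-[(tert-butyldimethylsilyloxy)methyl]-2-[4-(tert-butyldimethylsilyloxy)-3,5-dimethoxyphenyl]-7-methoxy-2,3-dihydrobenzofuran-5-yl]propanoate | COC(=O)CCc1cc(OC)c2c(c1)[C@H](CO[Si](C)(C)C(C)(C)C)[C@@H](c1cc(OC)c(O[Si](C)(C)C(C)(C)C)c(OC)c1)O2
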